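Numbering (eremophilane type): ring B = C1–C4, C5, C10; ring A = C5–C10; C8 = ring ketone; C11 = side-chain carbinol carbon; C2′ = stereocentre of the acyl group; β = face of the C5 methyl.
Cuts, in retrosynthetic order: the C11–O acyl bond, the carboxyl protecting group, C7–C11 (dienone half + pyruvate half), the C6=C7 unsaturation, then C3–O and C4–CH3, which go back to the C4 ketone of (S)-Wieland–Miescher ketone 1.
Enabling feature: C6=C7(–C11–O)–C8=O is a Morita–Baylis–Hillman retron. In ring A only C6 is a β-CH, because the other β-carbon, C10, is fully substituted. A removable thiolate therefore adds at C6 alone and makes C7 the only enolsilane carbon, matched in polarity to the ketone carbon of a chelated pyruvate.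
Forward: both rings come with 1. Ring B is edited under a C8 dithiolane (steps 1–7), ring A is oxidised to the dienone and masked as its PhS/OSiMe3 adduct (steps 8–9), the chain is joined (step 11), the mask leaves (step 12), the acid is freed and C11–OH is acylated (steps 13–14).
Stereochemistry: C5 from 1; C4 by α-face hydroboration; C3 by equatorial hydride delivery; C11 by the chiral Cu(II) catalyst; C2′ from (R)-2-methylbutanoic acid.

Key step: step 11

Assumption: (S)-Wieland–Miescher ketone, (R)-2-methylbutanoic acid and the (R,R)-tert-butyl-bis(oxazoline) ligand are taken as catalogue items in enantiopure form.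

Step 1
Reactants: 1 (S)-Wieland–Miescher ketone
Product: 2 C8-dithiolane ketone (spiro-1,3-dithiolane at C8; C9=C10 kept; C4 ketone free; 5β-CH3)
Conditions: HS(CH2)2SH, p-TsOH·H2O, AcOH, rt
Reagents that add atoms: ethane-1,2-dithiol, SCCS
Why: Acid-catalysed dithioketalisation picks the unhindered conjugated C8 carbonyl over the neopentyl C4 ketone and leaves C9=C10 in place, so ring A becomes inert to base, cuprate, borane and hydride; C5 is bought with 1.

Step 2
Reactants: 2 C8-dithiolane ketone
Product: 4 C3=C4 enol triflate (OTf on C4), via potassium enolate 3 (not isolated)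
Conditions: KHMDS, THF, −78 °C; then PhNTf2, −78 → 0 °C
Reagents that add atoms: N-phenylbis(trifluoromethanesulfonimide), O=S(=O)(C(F)(F)F)N(c1ccccc1)S(=O)(=O)C(F)(F)F; KHMDS, C[Si](C)(C)[N-][Si](C)(C)C.[K+] (potassium of 3 only)
Why: Enol triflate formation (ketone enolisation and O-triflation) gives one regioisomer, because C5 is quaternary and the C4 ketone can enolise only toward C3.

Step 3
Reactants: 4 C3=C4 enol triflate
Product: 5 4-methyl-3-ene dithiolane (C3=C4 bearing CH3 on C4; 5β-CH3)
Conditions: Me2CuLi (CuI, MeLi), THF, −15 → 0 °C
Reagents that add atoms: lithium dimethylcuprate, [Li+].C[Cu-]C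
Why: Organocuprate–vinyl triflate cross-coupling replaces triflate by methyl without moving the C3=C4 bond, and the soft cuprate leaves the dithiolane alone.

Step 4
Reactants: 5 4-methyl-3-ene dithiolane
Product: 7 3α-alcohol dithiolane (3α-OH; 4β-CH3; 5β-CH3), via 3α-alkylborane 6 (not isolated)
Conditions: BH3·THF, THF, 0 °C → rt; then NaBO3·4H2O, THF/H2O, rt
Reagents that add atoms: sodium perborate, [Na+].[O-]OB=O; borane–THF, B.C1CCOC1 (boron of 6 only)
Why: Hydroboration–oxidation adds H and B syn and anti-Markovnikov from the α face, opposite the axial 5β-methyl, which sets C4 (H α, CH3 β, cis to the C5 methyl) and puts oxygen on C3 with retention, while C9=C10 is shielded between the spiro C8 and the quaternary C5.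

Step 5
Reactants: 7 3α-alcohol dithiolane
Product: 8 3-ketone dithiolane (4β-CH3; 5β-CH3)
Conditions: Dess–Martin periodinane, dry CH2Cl2, 0 °C → rt
Reagents that add atoms: none
Why: Dess–Martin oxidation works under non-basic, anhydrous conditions, so C4 next to the new ketone should not epimerise and the dithiolane should stay intact.

Step 6
Reactants: 8 3-ketone dithiolane
Product: 10 3β-acetate dithiolane (3β-OAc axial; 4β-CH3; 5β-CH3), via lithium 3β-alkoxide 9 (not isolated)
Conditions: L-Selectride, THF, −78 °C; then Ac2O, DMAP (cat.), −78 °C → rt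
Reagents that add atoms: acetic anhydride, CC(=O)OC(C)=O; L-Selectride, [Li+].CCC(C)[BH-](C(C)CC)C(C)CC (lithium of 9 only)
Why: Bulky-hydride ketone reduction with in situ O-acetylation: the axial 5β-methyl blocks axial attack, so hydride enters equatorially from the α face and sets the axial 3β-oxygen (3S) cis to both methyl groups, and trapping the alkoxide avoids a peroxide work-up next to sulfur.

Step 7
Reactants: 10 3β-acetate dithiolane
Product: 11 3β-acetoxy enone, (4aR,5R,6S)-6-acetoxy-4a,5-dimethyl-4,4a,5,6,7,8-hexahydronaphthalen-2(3H)-one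
Conditions: MeI, CaCO3, MeCN/H2O, 45 °C
Reagents that add atoms: water, O
Why: Alkylative hydrolysis of the dithiolane (S-methylation, allylic thionium ion, capture by water) frees the enone under near-neutral conditions that spare the acetate.

Step 8
Reactants: 11 3β-acetoxy enone
Product: 12 3β-acetoxy dienone, (4aR,5R,6S)-6-acetoxy-4a,5-dimethyl-5,6,7,8-tetrahydronaphthalen-2(4aH)-one
Conditions: DDQ, 1,4-dioxane, reflux
Reagents that add atoms: none
Why: DDQ dehydrogenation of a 4-en-3-one-type enone under neutral conditions runs through the kinetic C7 enol with hydride loss from C6, the established way to cross-conjugated dienones, and touches no stereocentre.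

Step 9
Reactants: 12 3β-acetoxy dienone
Product: 13 6α-phenylthio enolsilane (C7=C8 bearing OSiMe3 on C8; C9=C10; 6α-SPh)
Conditions: PhSSiMe3, TBAF (1 mol %), THF, −20 °C → rt; volatiles removed, pentane filtration, used at once
Reagents that add atoms: (phenylthio)trimethylsilane, C[Si](C)(C)Sc1ccccc1
Why: Fluoride-initiated 1,4-addition of a thiosilane (thia-Michael addition with O-silyl transfer) can occur only at C6, the sole β-CH of ring A, with axial entry on the α face anti to the 5β-methyl as nucleophiles do at C1 of steroidal 1,4-dien-3-ones, and the neutral medium spares the acetate.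

Step 10
Reactants: 14 pyruvic acid; 15 allyl alcohol
Product: 16 allyl pyruvate
Conditions: p-TsOH (cat.), toluene, Dean–Stark, reflux
Reagents that add atoms: none
Why: Fischer esterification driven by azeotropic removal of water gives a pyruvate whose ester can later be removed without acid, base or hydrogen.

Step 11
Reactants: 13 6α-phenylthio enolsilane; 16 allyl pyruvate
Product: 18 aldol adduct (allyl (11R)-2-hydroxypropanoate unit on C7β; 6α-SPh; C8 ketone; C9=C10), via silyl ether 17 (not isolated)
Conditions: Cu(OTf)2 (10 mol %), (R,R)-t-Bu-box (11 mol %), THF, −78 → −20 °C; then 1 M HCl, THF, 0 °C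
Reagents that add atoms: none
Why: Allyl pyruvate binds through both carbonyl oxygens to the square-planar Cu(II)–bis(oxazoline) Lewis acid, the C7=C8 enolsilane of 13 attacks the activated ketone carbon C11 through an open transition state, and silyl transfer to the copper alkoxide releases 17 and the catalyst. The closest known reaction type is the Cu(II)–bis(oxazoline)-catalysed enantioselective Mukaiyama aldol addition of enolsilanes (silyl ketene thioacetals and ketone silyl enol ethers) to pyruvate esters, which builds exactly this kind of tertiary α-hydroxy ester. No ring is closed. C11 is set by the catalyst: the tert-butyl groups of the (R,R)-ligand cover the Si face of the chelated ketone, so C7 enters on the Re face and gives (11R), the mirror image of the (S)-carbinols known from the (S,S)-ligand, whereas C7 is set by the substrate (entry anti to the 6α-sulfide is expected) and is erased together with C6 in step 12, so either C7 epimer is productive. Site selectivity (C7, not C9 or C1) was secured in step 9, because only C6 could accept the thiolate and the cross-conjugated 2-silyloxydiene can pass electron density from oxygen only to C7. Chemoselectivity rests on chelation, since the acetate, the sulfide and the product ketone are monodentate and cannot compete with the 1,2-dicarbonyl unit for copper.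

Step 12
Reactants: 18 aldol adduct
Product: 20 hydroxy dienone allyl ester (C6=C7 restored; (11R)-OH free), via sulfoxide 19 (not isolated)
Conditions: m-CPBA (1.0 equiv), CH2Cl2, −78 °C; aq. NaHCO3 wash; then toluene, Et3N (cat.), 60 °C
Reagents that add atoms: m-CPBA, OOC(=O)c1cccc(Cl)c1 (its oxygen enters 19 only and leaves again with sulfur)
Why: Sulfide oxidation followed by sulfoxide elimination can use only C7–H (C5 is quaternary), so the mask leaves and C6=C7 returns; the trans C7 epimer goes by syn-elimination and the cis epimer by base-assisted loss of sulfenate, without touching C11, the electron-poor alkenes or the allyl group.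

Step 13
Reactants: 20 hydroxy dienone allyl ester
Product: 21 hydroxy acid ((11R)-2-hydroxypropanoic acid unit on C7 of dienone 12)
Conditions: Pd(PPh3)4 (3 mol %), PhNHMe, THF, rt
Reagents that add atoms: none
Why: Tsuji–Trost deallylation ionises only the unhindered allyl ester and passes the allyl group to N-methylaniline, while the free tertiary hydroxyl is no leaving group and the acetate and dienone see neither acid nor base.

Step 14
Reactants: 21 hydroxy acid; 22 (R)-2-methylbutanoic acid
Product: 25 target CNP0278920.1, via acid chloride 23 (not isolated), via mixed anhydride 24 (not isolated)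
Conditions: 22, (COCl)2, DMF (cat.), CH2Cl2, 0 °C → rt, concentrate; then 21, pyridine, CH2Cl2, 0 °C → rt; aq. NaHCO3 work-up, acidify
Reagents that add atoms: oxalyl chloride, ClC(=O)C(Cl)=O (chlorine of 23 only)
Why: O-acylation of an α-hydroxy acid with an acid chloride, as in the preparation of 2-acyloxyisobutyric acids: the carboxylate is acylated first and the mixed anhydride hands the acyl group to the neighbouring tertiary hydroxyl through a five-membered tetrahedral intermediate, so the hindered C11–OH is esterified without strong acid (no dienone–phenol rearrangement) and C2′ comes unchanged from 22.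

Compound list
1 | (S)-Wieland–Miescher ketone, (8aS)-8a-methyl-3,4,8,8a-tetrahydronaphthalene-1,6(2H,7H)-dione | O=C1CC[C@@]2(C)C(=C1)CCCC2=O | starting material
2 | C8-dithiolane ketone (enone carbonyl of 1 as spiro-1,3-dithiolane, C4 ketone free) | C1CSC2(S1)CC[C@@]3(C)C(=C2)CCCC3=O | intermediate
3 | potassium C3=C4 enolate of 2 | C1CSC2(S1)CC[C@@]3(C)C(=C2)CCC=C3[O-].[K+] | intermediate
4 | C3=C4 enol triflate | C1CSC2(S1)CC[C@@]3(C)C(=C2)CCC=C3OS(=O)(=O)C(F)(F)F | intermediate
5 | 4-methyl-3-ene dithiolane | C1CSC2(S1)CC[C@@]3(C)C(=C2)CCC=C3C | intermediate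
6 | 3α-alkylborane (BH2 on C3α, 4β-CH3) | C1CSC2(S1)CC[C@@]3(C)C(=C2)CC[C@@H](B)[C@@H]3C | intermediate
7 | 3α-alcohol dithiolane (3α-OH, 4β,5β-dimethyl) | C1CSC2(S1)CC[C@@]3(C)C(=C2)CC[C@@H](O)[C@@H]3C | intermediate
8 | 3-ketone dithiolane (4β,5β-dimethyl) | C1CSC2(S1)CC[C@@]3(C)C(=C2)CCC(=O)[C@@H]3C | intermediate
9 | lithium 3β-alkoxide | C1CSC2(S1)CC[C@@]3(C)C(=C2)CC[C@H]([O-])[C@@H]3C.[Li+] | intermediate
10 | 3β-acetate dithiolane | C1CSC2(S1)CC[C@@]3(C)C(=C2)CC[C@H](OC(C)=O)[C@@H]3C | intermediate
11 | 3β-acetoxy enone, (4aR,5R,6S)-6-acetoxy-4a,5-dimethyl-4,4a,5,6,7,8-hexahydronaphthalen-2(3H)-one | O=C1CC[C@@]2(C)C(=C1)CC[C@H](OC(C)=O)[C@@H]2C | intermediate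
12 | 3β-acetoxy dienone, (4aR,5R,6S)-6-acetoxy-4a,5-dimethyl-5,6,7,8-tetrahydronaphthalen-2(4aH)-one | O=C1C=C[C@@]2(C)C(=C1)CC[C@H](OC(C)=O)[C@@H]2C | intermediate
13 | 6α-phenylthio enolsilane (8-trimethylsilyloxy-7,9-diene) | C[Si](C)(C)OC1=C[C@H](Sc3ccccc3)[C@@]2(C)C(=C1)CC[C@H](OC(C)=O)[C@@H]2C | intermediate
14 | pyruvic acid | CC(=O)C(=O)O | starting material
15 | allyl alcohol | C=CCO | starting material
16 | allyl pyruvate | CC(=O)C(=O)OCC=C | intermediate
17 | C11 trimethylsilyl ether of the aldol adduct | C[Si](C)(C)O[C@@](C)(C(=O)OCC=C)[C@H]1[C@H](Sc3ccccc3)[C@@]2(C)C(=CC1=O)CC[C@H](OC(C)=O)[C@@H]2C | intermediate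
18 | aldol adduct (11R; side chain 7β; 6α-SPh) | O[C@@](C)(C(=O)OCC=C)[C@H]1[C@H](Sc3ccccc3)[C@@]2(C)C(=CC1=O)CC[C@H](OC(C)=O)[C@@H]2C | intermediate
19 | sulfoxide of 18 (both configurations at sulfur) | O[C@@](C)(C(=O)OCC=C)[C@H]1[C@H](S(=O)c3ccccc3)[C@@]2(C)C(=CC1=O)CC[C@H](OC(C)=O)[C@@H]2C | intermediate
20 | hydroxy dienone allyl ester (11R) | O[C@@](C)(C(=O)OCC=C)C1=C[C@@]2(C)C(=CC1=O)CC[C@H](OC(C)=O)[C@@H]2C | intermediate
21 | hydroxy acid (11R) | O[C@@](C)(C(=O)O)C1=C[C@@]2(C)C(=CC1=O)CC[C@H](OC(C)=O)[C@@H]2C | intermediate
22 | (R)-2-methylbutanoic acid | CC[C@@H](C)C(=O)O | starting material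
23 | (R)-2-methylbutanoyl chloride | CC[C@@H](C)C(Cl)=O | intermediate
24 | mixed anhydride of 21 (carboxyl) with 22, C11–OH still free | O[C@@](C)(C(=O)OC(=O)[C@H](C)CC)C1=C[C@@]2(C)C(=CC1=O)CC[C@H](OC(C)=O)[C@@H]2C | intermediate
25 | (2R)-2-[(7S,8R,8aR)-7-acetoxy-8,8a-dimethyl-3-oxo-3,5,6,7,8,8a-hexahydronaphthalen-2-yl]-2-{[(2R)-2-methylbutanoyl]oxy}propanoic acid | CC[C@@H](C)C(=O)O[C@@](C)(C(=O)O)C1=C[C@@]2(C)C(=CC1=O)CC[C@H](OC(C)=O)[C@@H]2C | target

Total step count: 14. Longest linear sequence: 13 (steps 1–9 and 11–14).

Steps most likely to fail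

Step 11. C–C bond formation may be too slow, because C7 is flanked by the 6α-sulfide on one face and the 5β-methyl on the other. The Lewis acid may also expel thiolate from C6 (retro-addition), and sulfur may bind or reduce copper. The fallback removes sulfur and moves the desaturation behind the C–C bond formation. It sets out from enone 11, which is enolised kinetically at C7 (LiHMDS with Me3SiCl as internal quench, THF, −78 °C; the ketone is deprotonated far faster than the acetate) to the cross-conjugated enolsilane F1. The same copper-catalysed Mukaiyama aldol addition to 16, now on the open α face of C7, should give after the acidic work-up the 6,7-dihydro hydroxy ketone F2, with C11 again under catalyst control. IBX dehydrogenation (DMSO, 65–75 °C) then introduces C6=C7, and the route is rejoined at 20.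

Step 9. Addition at the neopentyl C6 may stop at an unfavourable equilibrium, or silyl transfer may lag so that 1,2-adducts and desilylated material build up. The fallback separates C–S bond formation from O-silylation. It sets out from dienone 12. Protic thia-Michael addition of thiophenol (cat. Et3N, CH2Cl2), which is driven by C-protonation and is known at C1 of steroidal 1,4-dien-3-ones, gives the isolable 6α-phenylthio enone F3. Kinetic deprotonation at C7 with LiHMDS in the presence of Me3SiCl at −78 °C, below the temperature at which the β-thio enolate loses thiolate, brings the material back to 13.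

Step 14. The acyl shift to the tertiary hydroxyl may be slower than scrambling of the mixed anhydride, and pyridine may epimerise the acyl chloride at C2′ through the ketene. The fallback esterifies before the acid is freed. It sets out from allyl ester 20. The symmetrical (R)-2-methylbutanoic anhydride F4 (from 22 and DCC) and DMAP in CH2Cl2 (nucleophilic catalysis) give the allyl ester of the target F5. Tsuji–Trost deallylation under the conditions of step 13 then gives 25, because the unhindered allyl ester should ionise much faster than the tertiary C11 carboxylate next to the neopentyl C6.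

Further compounds
F1 | step 11 | cross-conjugated enolsilane of 11 (8-trimethylsilyloxy-7,9-diene, C6H2) | C[Si](C)(C)OC1=CC[C@@]2(C)C(=C1)CC[C@H](OC(C)=O)[C@@H]2C
F2 | step 11 | 6,7-dihydro hydroxy ketone (11R; side chain 7α) | O[C@@](C)(C(=O)OCC=C)[C@@H]1C[C@@]2(C)C(=CC1=O)CC[C@H](OC(C)=O)[C@@H]2C
F3 | step 9 | 6α-phenylthio enone | O=C1C[C@H](Sc3ccccc3)[C@@]2(C)C(=C1)CC[C@H](OC(C)=O)[C@@H]2C
F4 | step 14 | (R)-2-methylbutanoic anhydride | CC[C@@H](C)C(=O)OC(=O)[C@H](C)CC
F5 | step 14 | allyl ester of the target | CC[C@@H](C)C(=O)O[C@@](C)(C(=O)OCC=C)C1=C[C@@]2(C)C(=CC1=O)CC[C@H](OC(C)=O)[C@@H]2C
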